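A direct plan would make the tricyclo[4.2.1.1(2,5)]deca-3,7-diene core by dimerising two tautomeric cyclopropyl-methylcyclopentadienes, the 2-methyl diene A1 and the 5-methyl diene A2, themselves made by acid ionisation and 4π-closure of the cyclopropyl bis-allylic carbinol A3: sensitised [2+2] photodimerisation would give the cis-syn-cis cyclobutane A4, and a Cope rearrangement would then give the core. Its weakest steps would be:
- the cross-photodimerisation, which would have to select one hetero pair, one regiochemistry, the syn mode and one diene face out of more than a dozen dimers, with only a remote cyclopropane to tell the two enantiomeric cores apart;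
- the acid-induced dehydrative cyclisation, which would place a cation next to each cyclopropane (ring opening) and would need two diene tautomers to survive without 1,5-H scrambling;
- the one-pot double Grignard addition to an enol lactone that would give carbinol A3, with a ketone protected only as its magnesium enolate and the carbinol centre formed as a mixture.

**Plan of the new route**
- Cuts: C1–C8 and C4–C5 (two 5-endo-dig closures of enol carbons onto alkynes), C6–C7 and C2–C3 (two conjugate alkynylations), C3–CH3 (cross-coupling). The central ring C1–C9–C6–C5–C10–C2 is never cut: it is the ring of 4-methoxy-3-methylphenol, whose oxygen-bearing carbons become C10 and C9.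
- Enabling feature: C1, C2, C5 and C6 all lie α to C9 or C10, which sit 1,4 in the central six-membered ring (a hidden 2-methyl-1,4-benzoquinone). In each cyclopentene the cyclopropyl-bearing alkene carbon (C8, C4) is bonded to the carbon α′ to that carbonyl, so each ring is an enol/alkyne 5-endo-dig adduct.
- Because C3/C4 stay sp2 from alkyne to alkene, no substituent ever points at the facing C7=C8 bridge; that is what lets a stepwise closure reach the syn isomer.
- Ring order: central six-membered ring (from the arene), then ring A (C1, C8, C7, C6, C9), then ring B (C2, C3, C4, C5, C10) and with it the eight-membered ring.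
- The weak steps vanish: no dimerisation (one alkyne serves both halves, every bond joins defined partners); the core configuration comes from one catalyst-controlled addition at C6, relayed by ring constraints and a kinetic protonation; no cation is formed next to a cyclopropane; both side-chain ketones travel as dioxolanes.

Key step: step 12

Remark (assumption on the chemistry): atom numbers C1–C10 in the Why lines are those of the target; Cp is the cis-2,2-dimethyl-3-[2-(2-methyl-1,3-dioxolan-2-yl)ethyl]cyclopropyl group of alkyne 13, unchanged throughout; the ligand antipode that gives the 6R adduct 18 would be chosen by a screen of both antipodes.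

Step 1
Reactants: 1 (S)-(+)-carvone; 2 hydrogen chloride
Product: 4 (1R,6S)-3,7,7-trimethylbicyclo[4.1.0]hept-3-en-2-one, via tertiary chloride 3 (not isolated)
Conditions: HCl (g), Et2O, −10 °C; then t-BuOK, THF, 0 °C
Reagents that add atoms: none
Why: Markovnikov hydrochlorination and intramolecular α′-alkylation of the kinetic enolate (3-exo-tet) should close the cis-fused gem-dimethylcyclopropane, the carvone stereocentre fixing both cyclopropane centres.

Step 2
Reactants: 4 (1R,6S)-3,7,7-trimethylbicyclo[4.1.0]hept-3-en-2-one; 5 3-chloroperoxybenzoic acid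
Product: 6 (1R,7S)-4,8,8-trimethyl-3-oxabicyclo[5.1.0]oct-4-en-2-one
Conditions: mCPBA, CH2Cl2, 0 °C to rt
Reagents that add atoms: 3-chloroperoxybenzoic acid, OOC(=O)c1cccc(Cl)c1
Why: Baeyer–Villiger oxidation in which the alkenyl carbon migrates in preference to the cyclopropyl carbon should give the enol lactone without touching a stereocentre.

Step 3
Reactants: 6 (1R,7S)-4,8,8-trimethyl-3-oxabicyclo[5.1.0]oct-4-en-2-one; 7 methanol
Product: 8 methyl (1R,3S)-2,2-dimethyl-3-(3-oxobutyl)cyclopropane-1-carboxylate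
Conditions: K2CO3 (0.2 equiv), MeOH, 0 °C
Reagents that add atoms: methanol, CO
Why: Transesterification (acyl substitution) of the enol ester should release the methyl ketone as its enol and leave the cis-cyclopropane untouched at 0 °C.

Step 4
Reactants: 8 methyl (1R,3S)-2,2-dimethyl-3-(3-oxobutyl)cyclopropane-1-carboxylate; 9 ethane-1,2-diol
Product: 10 methyl (1R,3S)-2,2-dimethyl-3-[2-(2-methyl-1,3-dioxolan-2-yl)ethyl]cyclopropane-1-carboxylate
Conditions: ethylene glycol (5 equiv), pyridinium p-toluenesulfonate (10 mol %), benzene, reflux, Dean–Stark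
Reagents that add atoms: ethane-1,2-diol, OCCO
Why: Ketalisation of the ketone (the ester is inert) should mask the side chain for the organometallic and hydrazone steps.

Step 5
Reactants: 10 methyl (1R,3S)-2,2-dimethyl-3-[2-(2-methyl-1,3-dioxolan-2-yl)ethyl]cyclopropane-1-carboxylate; 11 dimethyl (1-diazo-2-oxopropyl)phosphonate
Product: 13 2-{2-[(1S,3S)-3-ethynyl-2,2-dimethylcyclopropyl]ethyl}-2-methyl-1,3-dioxolane (Cp–C≡CH), via aldehyde 12 (not isolated)
Conditions: i-Bu2AlH (1.1 equiv), CH2Cl2, −78 °C; then MeOH, K2CO3 (2 equiv), 11 (1.3 equiv), −78 °C to rt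
Reagents that add atoms: dimethyl (1-diazo-2-oxopropyl)phosphonate, CC(=O)C(=[N+]=[N-])P(=O)(OC)OC
Why: Partial reduction of the ester to the aldehyde and Seyferth–Gilbert homologation with the Ohira–Bestmann reagent in one pot should give the terminal alkyne with the cis-cyclopropane intact.

Step 6
Reactants: 14 4-methoxy-3-methylphenol; 7 methanol
Product: 15 4,4-dimethoxy-3-methylcyclohexa-2,5-dien-1-one
Conditions: PhI(OAc)2 (1.1 equiv), MeOH, 0 °C
Reagents that add atoms: methanol, CO
Why: Oxidative dearomatisation of the para-methoxyphenol in methanol should give the quinone monoketal, a cross-conjugated dienone that cannot re-aromatise.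

Step 7
Reactants: 15 4,4-dimethoxy-3-methylcyclohexa-2,5-dien-1-one; 13 Cp–C≡CH; 16 water
Product: 18 (6R)-6-(Cp-ethynyl)-2-methylcyclohex-2-ene-1,4-dione, via ketal 17 (not isolated)
Conditions: 13, n-BuLi, THF, −78 °C, then Me2AlCl; Ni(acac)2 (5 mol %), chiral cyano-bis(oxazoline) ligand (6 mol %), i-Bu2AlH (5 mol %), Et2O–THF, −20 °C; then 5% aq. oxalic acid, THF, 0 °C
Reagents that add atoms: water, O
Why: Nickel-catalysed enantioselective conjugate addition of the dimethylaluminium acetylide should go to the unsubstituted β-carbon (not the methyl-bearing one), the ligand choosing the enantiotopic face and so setting C6, the only core stereocentre set by a reagent; mild hydrolysis of the allylic dimethyl ketal (faster than the dioxolane) then unveils the C9 carbonyl.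

Step 8
Reactants: 18 (6R)-6-(Cp-ethynyl)-2-methylcyclohex-2-ene-1,4-dione; 13 Cp–C≡CH; 19 tert-butyldimethylsilyl trifluoromethanesulfonate
Product: 20 (5R)-4-[(tert-butyldimethylsilyl)oxy]-2,5-bis(Cp-ethynyl)-3-methylcyclohex-3-en-1-one (both C2 epimers)
Conditions: 13, n-BuLi, THF, −78 °C, then ZnBr2; 18, TBSOTf (1.2 equiv), Et2O–THF, −40 °C
Reagents that add atoms: tert-butyldimethylsilyl trifluoromethanesulfonate, CC(C)(C)[Si](C)(C)OS(=O)(=O)C(F)(F)F
Why: Silyl-triflate-promoted conjugate alkynylation should deliver the alkynylzinc to the unsubstituted alkene carbon (future C2) and trap the C9 enolate regiospecifically as the silyl enol ether towards the methyl-bearing carbon (future C1); no base is present, which should keep the enolisable ene-dione from tautomerising to a hydroquinone, and the C2 mixture is corrected in step 10.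

Step 9
Reactants: 20 (5R)-4-[(tert-butyldimethylsilyl)oxy]-2,5-bis(Cp-ethynyl)-3-methylcyclohex-3-en-1-one
Product: 21 2-(Cp-ethynyl)-7-Cp-1-methylbicyclo[3.2.1]oct-6-ene-3,8-dione (both C2 epimers)
Conditions: (Ph3P)AuCl (5 mol %), AgBF4 (5 mol %), MeOH (2 equiv), CH2Cl2, 0 °C to rt
Reagents that add atoms: none
Why: Proposed new method: cationic monovalent gold should π-activate the C6-bound alkyne on its outer face so that the tetrasubstituted silyl enol ether carbon (C1) attacks the cyclopropyl-bearing alkyne carbon (C8) anti to gold in a 5-endo-dig Conia-ene closure, methanol removing the silyl group and protodeauration leaving H at C7; the quaternary centre C1 can form only on the face that carries the alkyne at C6; closest known reaction type is the gold-catalysed 5-endo-dig carbocyclisation of silyl enol ethers onto alkynes, here with the alkyne on the α′-carbon so that a bridged cyclopent-3-enone (ring A) results.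

Step 10
Reactants: 21 2-(Cp-ethynyl)-7-Cp-1-methylbicyclo[3.2.1]oct-6-ene-3,8-dione (both C2 epimers)
Product: 22 2-endo-(Cp-ethynyl)-7-Cp-1-methylbicyclo[3.2.1]oct-6-ene-3,8-dione (alkynyl group on the face of the C6=C7 bridge)
Conditions: t-BuOK (1.1 equiv), THF, −20 °C; then −78 °C, AcOH (2 equiv) in THF
Reagents that add atoms: none
Why: Thermodynamic enolisation of the C10 ketone towards the alkynyl-bearing C2 (conjugated enolate; the C9 ketone has only bridgehead and quaternary neighbours) erases C2, and kinetic protonation from the open face of the carbonyl bridge, away from the C7=C8 bridge and its cyclopropyl group, should funnel both epimers into the endo-alkynyl ketone (stereoconvergent deprotonation–reprotonation).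

Step 11
Reactants: 22 2-endo-(Cp-ethynyl)-7-Cp-1-methylbicyclo[3.2.1]oct-6-ene-3,8-dione; 23 chlorotrimethylsilane
Product: 24 2-endo-(Cp-ethynyl)-7-Cp-1-methyl-3-[(trimethylsilyl)oxy]bicyclo[3.2.1]octa-3,6-dien-8-one
Conditions: i-Pr2NLi (1.1 equiv), TMSCl (3 equiv, in situ), THF, −78 °C
Reagents that add atoms: chlorotrimethylsilane, C[Si](C)(C)Cl
Why: Kinetic enolisation with in situ silyl trapping should remove a proton from the unhindered CH2 (future C5) rather than the shielded methine at C2, giving the regiodefined silyl enol ether without epimerising C2.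

Step 12
Reactants: 24 2-endo-(Cp-ethynyl)-7-Cp-1-methyl-3-[(trimethylsilyl)oxy]bicyclo[3.2.1]octa-3,6-dien-8-one; 25 mercury dichloride; 26 N-iodosuccinimide
Product: 28 syn-3-iodo-1-methyl-4,8-bis(Cp)tricyclo[4.2.1.1(2,5)]deca-3,7-diene-9,10-dione, via vinylmercury chloride 27 (not isolated)
Conditions: HgCl2 (1.1 equiv), (Me3Si)2NH (0.2 equiv), CH2Cl2, 0 °C to rt; then NIS (1.2 equiv), rt, dark
Reagents that add atoms: N-iodosuccinimide, O=C1CCC(=O)N1I
Why: Proposed new method: HgCl2 should coordinate the C2-bound alkyne on its outer face, the C5 enol carbon adding anti to the metal at the cyclopropyl-bearing carbon C4 (5-endo-dig, Markovnikov) while chloride takes the silyl group, and NIS then cleaves the vinylmercury chloride 27 with retention to the C3 iodide. The closest known reaction type is the Conia-type carbocyclisation of alkynyl silyl enol ethers induced by divalent mercury (or catalysed by gold), followed by iododemercuration. Ring B (C2, C3, C4, C5, C10) closes 5-endo-dig and with it the eight-membered ring and the boat of the central ring; C3 and C4 stay sp2 from alkyne to alkene, so nothing points at the facing C7=C8 bridge, which is why this closure, unlike aldol, pinacol or metathesis closures, can give the syn isomer. The new stereocentre C5 is dictated by the bridge, since C4 can reach C5 only on the face on which the alkyne at C2 sits (set endo in step 10), and C2 cannot epimerise because the medium is non-basic, the C9 ketone is non-enolisable and the C10 oxygen is silylated. The step needs chemoselectivity for the alkyne over the two alkenes and the cyclopropanes (soft, dry Lewis acid, no proton source) and attack at C4 rather than C3 (the 4-exo mode is strained and the cyclopropyl group stabilises developing charge at C4).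

Step 13
Reactants: 28 syn-3-iodo-1-methyl-4,8-bis(Cp)tricyclo[4.2.1.1(2,5)]deca-3,7-diene-9,10-dione; 29 methylzinc chloride
Product: 30 syn-1,3-dimethyl-4,8-bis(Cp)tricyclo[4.2.1.1(2,5)]deca-3,7-diene-9,10-dione
Conditions: MeZnCl (3 equiv), Pd(t-Bu3P)2 (5 mol %), THF–NMP, 50 °C
Reagents that add atoms: methylzinc chloride, C[Zn]Cl
Why: Negishi coupling of the hindered vinyl iodide should install the C3 methyl group with retention at the ring alkene, the bulky electron-rich phosphine speeding oxidative addition and the ketones being inert to the organozinc.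

Step 14
Reactants: 30 syn-1,3-dimethyl-4,8-bis(Cp)tricyclo[4.2.1.1(2,5)]deca-3,7-diene-9,10-dione; 31 4-methylbenzenesulfonohydrazide
Product: 33 (1S,2S,5S,6S)-1,3-dimethyl-4,8-bis(Cp)tricyclo[4.2.1.1(2,5)]deca-3,7-diene, via bis(tosylhydrazone) 32 (not isolated)
Conditions: TsNHNH2 (2.5 equiv), EtOH, 50 °C; then catecholborane (5 equiv), CHCl3, 0 °C; NaOAc·3H2O, 60 °C
Reagents that add atoms: none
Why: Tosylhydrazone formation at the two strained bridge ketones and mild hydride reduction with loss of nitrogen and sulfinate (a Wolff–Kishner-type deoxygenation below 60 °C) should turn C9 and C10 into CH2 without alkene migration, since both ketones are β,γ-unsaturated with bridgehead α-carbons.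

Step 15
Reactants: 33 (1S,2S,5S,6S)-1,3-dimethyl-4,8-bis(Cp)tricyclo[4.2.1.1(2,5)]deca-3,7-diene; 16 water
Product: 34 (1S,2S,5S,6S)-1,3-dimethyl-4,8-bis[(1R,3S)-2,2-dimethyl-3-(3-oxobutyl)cyclopropyl]tricyclo[4.2.1.1(2,5)]deca-3,7-diene (target)
Conditions: pyridinium p-toluenesulfonate (0.2 equiv), acetone–H2O (10:1), 40 °C
Reagents that add atoms: water, O
Why: Mild acid-catalysed hydrolysis (transketalisation) of the two dioxolanes should free both methyl ketones under conditions too weak to protonate the vinylcyclopropanes.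

**Compound list**
1 | (S)-(+)-carvone | CC1=CC[C@@H](CC1=O)C(C)=C | starting material
2 | hydrogen chloride | Cl | starting material
3 | (5S)-5-(2-chloropropan-2-yl)-2-methylcyclohex-2-en-1-one | CC1=CC[C@@H](CC1=O)C(C)(C)Cl | intermediate
4 | (1R,6S)-3,7,7-trimethylbicyclo[4.1.0]hept-3-en-2-one | CC1=CC[C@H]2[C@@H](C1=O)C2(C)C | intermediate
5 | 3-chloroperoxybenzoic acid | OOC(=O)c1cccc(Cl)c1 | starting material
6 | (1R,7S)-4,8,8-trimethyl-3-oxabicyclo[5.1.0]oct-4-en-2-one | CC1=CC[C@H]2[C@@H](C(=O)O1)C2(C)C | intermediate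
7 | methanol | CO | starting material
8 | methyl (1R,3S)-2,2-dimethyl-3-(3-oxobutyl)cyclopropane-1-carboxylate | COC(=O)[C@@H]1[C@H](CCC(C)=O)C1(C)C | intermediate
9 | ethane-1,2-diol | OCCO | starting material
10 | methyl (1R,3S)-2,2-dimethyl-3-[2-(2-methyl-1,3-dioxolan-2-yl)ethyl]cyclopropane-1-carboxylate | COC(=O)[C@@H]1[C@H](CCC2(C)OCCO2)C1(C)C | intermediate
11 | dimethyl (1-diazo-2-oxopropyl)phosphonate | CC(=O)C(=[N+]=[N-])P(=O)(OC)OC | starting material
12 | (1R,3S)-2,2-dimethyl-3-[2-(2-methyl-1,3-dioxolan-2-yl)ethyl]cyclopropane-1-carbaldehyde | O=C[C@@H]1[C@H](CCC2(C)OCCO2)C1(C)C | intermediate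
13 | 2-{2-[(1S,3S)-3-ethynyl-2,2-dimethylcyclopropyl]ethyl}-2-methyl-1,3-dioxolane (Cp–C≡CH, cis) | C#C[C@@H]1[C@H](CCC2(C)OCCO2)C1(C)C | intermediate
14 | 4-methoxy-3-methylphenol | COc1ccc(O)cc1C | starting material
15 | 4,4-dimethoxy-3-methylcyclohexa-2,5-dien-1-one | COC1(OC)C=CC(=O)C=C1C | intermediate
16 | water | O | starting material
17 | (5R)-5-(Cp-ethynyl)-4,4-dimethoxy-3-methylcyclohex-2-en-1-one | COC1(OC)C(C)=CC(=O)C[C@@H]1C#C[C@@H]2[C@H](CCC3(C)OCCO3)C2(C)C | intermediate
18 | (6R)-6-(Cp-ethynyl)-2-methylcyclohex-2-ene-1,4-dione | O=C1C(C)=CC(=O)C[C@@H]1C#C[C@@H]2[C@H](CCC3(C)OCCO3)C2(C)C | intermediate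
19 | tert-butyldimethylsilyl trifluoromethanesulfonate | CC(C)(C)[Si](C)(C)OS(=O)(=O)C(F)(F)F | starting material
20 | (5R)-4-[(tert-butyldimethylsilyl)oxy]-2,5-bis(Cp-ethynyl)-3-methylcyclohex-3-en-1-one (C2 epimers) | CC1=C(O[Si](C)(C)C(C)(C)C)[C@@H](C#C[C@@H]2[C@H](CCC3(C)OCCO3)C2(C)C)CC(=O)C1C#C[C@@H]4[C@H](CCC5(C)OCCO5)C4(C)C | intermediate
21 | 2-(Cp-ethynyl)-7-Cp-1-methylbicyclo[3.2.1]oct-6-ene-3,8-dione (C2 epimers; bridgeheads as in 22) | C1(=C[C@@H]2C(=O)[C@@]1(C)C(C#C[C@@H]3[C@H](CCC4(C)OCCO4)C3(C)C)C(=O)C2)[C@@H]5[C@H](CCC6(C)OCCO6)C5(C)C | intermediate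
22 | 2-endo-(Cp-ethynyl)-7-Cp-1-methylbicyclo[3.2.1]oct-6-ene-3,8-dione (alkynyl cis to the C6=C7 bridge, H-2 towards C8) | C1(=C[C@@H]2C(=O)[C@@]1(C)[C@H](C#C[C@@H]3[C@H](CCC4(C)OCCO4)C3(C)C)C(=O)C2)[C@@H]5[C@H](CCC6(C)OCCO6)C5(C)C | intermediate
23 | chlorotrimethylsilane | C[Si](C)(C)Cl | starting material
24 | 2-endo-(Cp-ethynyl)-7-Cp-1-methyl-3-[(trimethylsilyl)oxy]bicyclo[3.2.1]octa-3,6-dien-8-one | C1(=C[C@@H]2C(=O)[C@@]1(C)[C@H](C#C[C@@H]3[C@H](CCC4(C)OCCO4)C3(C)C)C(O[Si](C)(C)C)=C2)[C@@H]5[C@H](CCC6(C)OCCO6)C5(C)C | intermediate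
25 | mercury dichloride | Cl[Hg]Cl | starting material
26 | N-iodosuccinimide | O=C1CCC(=O)N1I | starting material
27 | syn-3-(chloromercurio)-1-methyl-4,8-bis(Cp)tricyclo[4.2.1.1(2,5)]deca-3,7-diene-9,10-dione | C1(=C[C@@H]2C(=O)[C@@]1(C)[C@H]3C(=O)[C@@H]2C([C@@H]4[C@H](CCC5(C)OCCO5)C4(C)C)=C3[Hg]Cl)[C@@H]6[C@H](CCC7(C)OCCO7)C6(C)C | intermediate
28 | syn-3-iodo-1-methyl-4,8-bis(Cp)tricyclo[4.2.1.1(2,5)]deca-3,7-diene-9,10-dione (core configured as in 34) | C1(=C[C@@H]2C(=O)[C@@]1(C)[C@H]3C(=O)[C@@H]2C([C@@H]4[C@H](CCC5(C)OCCO5)C4(C)C)=C3I)[C@@H]6[C@H](CCC7(C)OCCO7)C6(C)C | intermediate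
29 | methylzinc chloride | C[Zn]Cl | starting material
30 | syn-1,3-dimethyl-4,8-bis(Cp)tricyclo[4.2.1.1(2,5)]deca-3,7-diene-9,10-dione | C1(=C[C@@H]2C(=O)[C@@]1(C)[C@H]3C(=O)[C@@H]2C([C@@H]4[C@H](CCC5(C)OCCO5)C4(C)C)=C3C)[C@@H]6[C@H](CCC7(C)OCCO7)C6(C)C | intermediate
31 | 4-methylbenzenesulfonohydrazide | Cc1ccc(cc1)S(=O)(=O)NN | starting material
32 | 9,10-bis(tosylhydrazone) of 30 | C1(=C[C@@H]2C(=NNS(=O)(=O)c8ccc(C)cc8)[C@@]1(C)[C@H]3C(=NNS(=O)(=O)c9ccc(C)cc9)[C@@H]2C([C@@H]4[C@H](CCC5(C)OCCO5)C4(C)C)=C3C)[C@@H]6[C@H](CCC7(C)OCCO7)C6(C)C | intermediate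
33 | (1S,2S,5S,6S)-1,3-dimethyl-4,8-bis(Cp)tricyclo[4.2.1.1(2,5)]deca-3,7-diene (bis-dioxolane of the target) | C1(=C[C@@H]2C[C@@]1(C)[C@H]3C[C@@H]2C([C@@H]4[C@H](CCC5(C)OCCO5)C4(C)C)=C3C)[C@@H]6[C@H](CCC7(C)OCCO7)C6(C)C | intermediate
34 | (1S,2S,5S,6S)-1,3-dimethyl-4,8-bis[(1R,3S)-2,2-dimethyl-3-(3-oxobutyl)cyclopropyl]tricyclo[4.2.1.1(2,5)]deca-3,7-diene (syn) | CC(=O)CC[C@H]1[C@@H](C2=C[C@@H]3C[C@@]2(C)[C@H]2C[C@@H]3C([C@@H]3[C@H](CCC(C)=O)C3(C)C)=C2C)C1(C)C | target

Total step count: 15. Longest linear sequence: 14 (steps 1–5 and 7–15; step 6 is a one-step side branch).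

**Steps most likely to fail**

Step 12 (labelled, key step). The boat-like approach of the C5 enol carbon to the alkyne beneath the C7=C8 bridge may be too slow, so that loss of the silyl group back to ketone 22 or attack of the mercury salt on the alkenes takes over. The fallback sets out from 24 and separates ring closure from halogenation with an isolable organogold: preformed (Ph3P)AuNTf2 (1.05 equiv) with Et3N in CH2Cl2 should give by anti-carboauration the vinylgold complex syn-1-methyl-3-[(triphenylphosphine)aurio]-4,8-bis(Cp)tricyclo[4.2.1.1(2,5)]deca-3,7-diene-9,10-dione F1, and iododeauration of this complex with NIS brings the route back at 28.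

Step 9 (labelled). The 5-endo attack that must create the quaternary C1 next to the cyclopropyl-bearing carbon may lose to protodesilylation of the enol ether or to opening of the alkynylcyclopropane by the π-acid. The fallback sets out from 20 and uses stoichiometric carbomercuration and protodemercuration: HgCl2 with (Me3Si)2NH in CH2Cl2 should give the vinylmercury compound 6-(chloromercurio)-2-(Cp-ethynyl)-7-Cp-1-methylbicyclo[3.2.1]oct-6-ene-3,8-dione F2, which HCl (1 equiv) in Et2O–THF at 0 °C converts to 21, where the route is rejoined.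

Step 14. One hydrazide may bridge the two facing carbonyl groups (transannular condensation), or hydrazone formation may stall at the hindered bridge ketones. The fallback sets out from 30 and is a twofold Barton–McCombie deoxygenation: NaBH4 with CeCl3·7H2O in MeOH should give syn-1,3-dimethyl-4,8-bis(Cp)tricyclo[4.2.1.1(2,5)]deca-3,7-diene-9,10-diol F3, 1,1′-thiocarbonyldiimidazole with DMAP in 1,2-dichloroethane should convert it to its 9,10-bis(imidazol-1-ylthiocarbonyl) ester F4, and Bu3SnH with AIBN in toluene at 80 °C returns the route at 33.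

Further compounds
F1 | step 12 | syn-1-methyl-3-[(triphenylphosphine)aurio]-4,8-bis(Cp)tricyclo[4.2.1.1(2,5)]deca-3,7-diene-9,10-dione | C1(=C[C@@H]2C(=O)[C@@]1(C)[C@H]3C(=O)[C@@H]2C([C@@H]4[C@H](CCC5(C)OCCO5)C4(C)C)=C3[Au-][P+](c4ccccc4)(c5ccccc5)c6ccccc6)[C@@H]7[C@H](CCC8(C)OCCO8)C7(C)C
F2 | step 9 | 6-(chloromercurio)-2-(Cp-ethynyl)-7-Cp-1-methylbicyclo[3.2.1]oct-6-ene-3,8-dione (C2 epimers) | C1(=C([Hg]Cl)[C@@H]2C(=O)[C@@]1(C)C(C#C[C@@H]3[C@H](CCC4(C)OCCO4)C3(C)C)C(=O)C2)[C@@H]5[C@H](CCC6(C)OCCO6)C5(C)C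
F3 | step 14 | syn-1,3-dimethyl-4,8-bis(Cp)tricyclo[4.2.1.1(2,5)]deca-3,7-diene-9,10-diol | C1(=C[C@@H]2C(O)[C@@]1(C)[C@H]3C(O)[C@@H]2C([C@@H]4[C@H](CCC5(C)OCCO5)C4(C)C)=C3C)[C@@H]6[C@H](CCC7(C)OCCO7)C6(C)C
F4 | step 14 | 9,10-bis(imidazol-1-ylthiocarbonyl) ester of F3 | C1(=C[C@@H]2C(OC(=S)n8ccnc8)[C@@]1(C)[C@H]3C(OC(=S)n8ccnc8)[C@@H]2C([C@@H]4[C@H](CCC5(C)OCCO5)C4(C)C)=C3C)[C@@H]6[C@H](CCC7(C)OCCO7)C6(C)C
A1 | direct plan | 4-[(1S,3R)-2,2-dimethyl-3-(2-methylcyclopenta-1,4-dien-1-yl)cyclopropyl]butan-2-one | CC1=C([C@@H]2[C@H](CCC(C)=O)C2(C)C)C=CC1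
A2 | direct plan | 4-[(1S,3R)-2,2-dimethyl-3-(5-methylcyclopenta-1,4-dien-1-yl)cyclopropyl]butan-2-one | CC1=CCC=C1[C@@H]1[C@H](CCC(C)=O)C1(C)C
A3 | direct plan | 4-[(1S,3R)-3-(3-hydroxy-2-methylpenta-1,4-dien-3-yl)-2,2-dimethylcyclopropyl]butan-2-one | CC(=O)CC[C@H]1[C@@H](C(O)(C=C)C(C)=C)C1(C)C
A4 | direct plan | cis-syn-cis head-to-head [2+2] dimer of A1 and A2 (4,10-dimethyl-1,3-dicyclopropyl-tricyclo[5.3.0.0(2,6)]deca-3,9-diene type) | CC1=C([C@@H]3[C@H](CCC(C)=O)C3(C)C)[C@@H]2[C@H](C1)[C@@H]1CC=C(C)[C@]21[C@@H]1[C@H](CCC(C)=O)C1(C)C
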